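**Retrosynthetic overview**
1. The target comes from a 3β,18-dihydroxyhalim-5-ene tert-butyl ester by 18-O-acetylation, radical removal of the 3β-hydroxyl and ester cleavage.
2. Key disconnection: that bicycle comes from an acyclic (14S,15S)-epoxy-6E,10E-dienoate in one acid-triggered flask. Ring A closes first (C4–C5) and ring B second (C9–C10). The labdan-8-yl cation then runs H9→C8, Me10→C9, H5→C10 and loses H6.
3. The epoxy alcohol comes from Sharpless epoxidation of the E-allylic alcohol made by terminal SeO2 hydroxylation of tert-butyl (R)-2,3-dihydrogeranylgeranoate.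
4. That ester comes from asymmetric copper hydride conjugate reduction (sets C13) of the enoate made by HWE olefination of farnesylacetone.

Assumption: halimane (diterpene) numbering is used for the ring compounds, and (S)-DTBM-SEGPHOS is taken as the antipode that gives 3R from the 2E-enoate; if the sense is opposite, its mirror image is used.

**Step 1**
Reactants: 1 (5E,9E)-farnesylacetone; 2 tert-butyl diethylphosphonoacetate
Product: 3 tert-butyl (2E,6E,10E)-3,7,11,15-tetramethylhexadeca-2,6,10,14-tetraenoate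
Conditions: NaH, THF, 0 → 50 °C; 2Z isomer removed on silica
Reagents that add atoms: none
Why: Horner–Wadsworth–Emmons olefination of the methyl ketone with the stabilised phosphonate anion is E-selective (about 4:1), leaves the existing E-alkenes untouched and forms no stereocentre.

**Step 2**
Reactants: 3 tert-butyl (2E,6E,10E)-3,7,11,15-tetramethylhexadeca-2,6,10,14-tetraenoate
Product: 4 tert-butyl (3R,6E,10E)-3,7,11,15-tetramethylhexadeca-6,10,14-trienoate
Conditions: Cu(OAc)2·H2O (2 mol%), (S)-DTBM-SEGPHOS (2.2 mol%), (EtO)2MeSiH, t-BuOH, toluene, 0 °C → rt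
Reagents that add atoms: none
Why: In this asymmetric conjugate reduction, ligated monovalent copper hydride adds hydride only to the β-carbon of the conjugated ester, the bisphosphine choosing the face of the pure 2E-alkene so that C13 (chain C3) is set as R while the three isolated alkenes stay inert.

**Step 3**
Reactants: 4 tert-butyl (3R,6E,10E)-3,7,11,15-tetramethylhexadeca-6,10,14-trienoate
Product: 5 tert-butyl (3R,6E,10E,14E)-16-hydroxy-3,7,11,15-tetramethylhexadeca-6,10,14-trienoate
Conditions: SeO2 (0.3 equiv), t-BuOOH (decane), salicylic acid (0.1 equiv), CH2Cl2, 0 °C → rt, stopped near 50% conversion, 4 recycled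
Reagents that add atoms: tert-butyl hydroperoxide CC(C)(C)OO (terminal oxidant); selenium dioxide O=[Se]=O (catalytic oxygen carrier)
Why: Riley allylic oxidation under catalytic conditions (ene reaction, then [2,3]-shift) prefers the least hindered terminal isopropylidene group and gives only the E-hydroxymethyl isomer, the geometry that later places C18 in the equatorial 4α position.

**Step 4**
Reactants: 5 tert-butyl (3R,6E,10E,14E)-16-hydroxy-3,7,11,15-tetramethylhexadeca-6,10,14-trienoate
Product: 6 tert-butyl (3R,6E,10E)-13-[(2S,3S)-3-(hydroxymethyl)-3-methyloxiran-2-yl]-3,7,11-trimethyltrideca-6,10-dienoate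
Conditions: Ti(OiPr)4 (10 mol%), L-(+)-diethyl tartrate (12 mol%), t-BuOOH, MS 4A, CH2Cl2, −20 °C
Reagents that add atoms: tert-butyl hydroperoxide CC(C)(C)OO
Why: Katsuki–Sharpless asymmetric epoxidation is hydroxyl-directed, so only the allylic alcohol alkene reacts, and L-(+)-tartrate delivers oxygen to the same face as in (2S,3S)-epoxygeraniol, setting both epoxide carbons as S.

**Step 5**
Reactants: 6 tert-butyl (3R,6E,10E)-13-[(2S,3S)-3-(hydroxymethyl)-3-methyloxiran-2-yl]-3,7,11-trimethyltrideca-6,10-dienoate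
Product: 9 tert-butyl (13R)-3β,18-dihydroxyhalim-5-en-15-oate, via labdan-8-yl cation 7 (not isolated), via halim-5-yl cation 8 (not isolated)
Conditions: HNTf2 (20 mol%), CH2Cl2, −78 °C, 6 added over 2 h (final 5 mM); Et3N quench at −78 °C
Reagents that add atoms: none
Why: Proposed new method: the protonated epoxide opens at tertiary C4 with anti participation of the 10E-alkene and the second E-alkene follows through a chair–chair array (known acid-promoted hydroxy-epoxide polyene bicyclisation), so the epoxide configuration and the E-geometries fix 3β-OH, 4α-CH2OH, 5α-H, 10β-Me and 9α-H in cation 7; because triflimide is neither base nor nucleophile and the medium is dilute, 7 is not quenched but relaxes by the biosynthetic suprafacial antiperiplanar 1,2-shifts H9α→C8, Me10β→C9 and H5α→C10 (closest known type: BF3-induced friedo rearrangements labdane→halimane, drimane→4,9-friedodrimane, lanostane→cucurbitane), which set 8β-Me, 9β-Me and 10α-H; the run stops at cation 8 because one more methyl shift would put the charge on C4 between two C–O bonds, and the only base in reach, the 18-hydroxyl with its hydrogen-bonded triflimide, takes the axial 6α-H through a six-membered transition state to give the 5-ene kinetically.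

**Step 6**
Reactants: 9 tert-butyl (13R)-3β,18-dihydroxyhalim-5-en-15-oate
Product: 11 tert-butyl (13R)-18-acetoxy-3β-(imidazol-1-ylthiocarbonyloxy)halim-5-en-15-oate, via 18-monoacetate 10 (not isolated)
Conditions: AcCl (1.1 equiv), 2,4,6-collidine, ClCH2CH2Cl, −20 °C; then 1,1'-thiocarbonyldiimidazole (3 equiv), DMAP, 80 °C
Reagents that add atoms: acetyl chloride CC(=O)Cl; 1,1'-thiocarbonyldiimidazole S=C(n1ccnc1)n1ccnc1
Why: The primary 18-OH is acylated much faster than the axial 3β-OH next to quaternary C4 (selective primary acylation with AcCl/collidine), after which the remaining alcohol is thioacylated as the first half of a Barton–McCombie deoxygenation, and no stereocentre is touched.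

**Step 7**
Reactants: 11 tert-butyl (13R)-18-acetoxy-3β-(imidazol-1-ylthiocarbonyloxy)halim-5-en-15-oate
Product: 12 tert-butyl (13R)-18-acetoxyhalim-5-en-15-oate
Conditions: Bu3SnH (3 equiv, 0.5 M), AIBN (0.2 equiv), toluene, 100 °C
Reagents that add atoms: none
Why: In this Barton–McCombie radical deoxygenation the stannyl radical adds to C=S, the secondary C3–O bond fragments, and the high stannane concentration delivers hydrogen faster than the homoallylic C3 radical can attack the 5-ene, so only the C3 stereocentre is erased.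

**Step 8**
Reactants: 12 tert-butyl (13R)-18-acetoxyhalim-5-en-15-oate
Product: 14 (13R)-18-acetoxyhalim-5-en-15-oic acid (CNP0148247.1), via trimethylsilyl ester 13 (not isolated)
Conditions: TMSOTf (2 equiv), 2,6-lutidine (3 equiv), CH2Cl2, 0 °C → rt; pH 4 aqueous work-up
Reagents that add atoms: none
Why: Silyl triflate-mediated tert-butyl ester cleavage (loss of isobutene from the O-silylated ester, then hydrolysis of the silyl ester) runs under lutidine buffer, so no free strong acid can move the 5-ene, and the neopentyl acetate and all stereocentres survive.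

**Compound list**
1 | (5E,9E)-farnesylacetone, (5E,9E)-6,10,14-trimethylpentadeca-5,9,13-trien-2-one | CC(C)=CCC/C(C)=C/CC/C(C)=C/CCC(C)=O | starting material
2 | tert-butyl diethylphosphonoacetate | CCOP(=O)(CC(=O)OC(C)(C)C)OCC | starting material
3 | tert-butyl (2E,6E,10E)-3,7,11,15-tetramethylhexadeca-2,6,10,14-tetraenoate | CC(C)=CCC/C(C)=C/CC/C(C)=C/CC/C(C)=C/C(=O)OC(C)(C)C | intermediate
4 | tert-butyl (3R,6E,10E)-3,7,11,15-tetramethylhexadeca-6,10,14-trienoate | CC(C)=CCC/C(C)=C/CC/C(C)=C/CC[C@@H](C)CC(=O)OC(C)(C)C | intermediate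
5 | tert-butyl (3R,6E,10E,14E)-16-hydroxy-3,7,11,15-tetramethylhexadeca-6,10,14-trienoate | OC/C(C)=C/CC/C(C)=C/CC/C(C)=C/CC[C@@H](C)CC(=O)OC(C)(C)C | intermediate
6 | tert-butyl (3R,6E,10E)-13-[(2S,3S)-3-(hydroxymethyl)-3-methyloxiran-2-yl]-3,7,11-trimethyltrideca-6,10-dienoate | OC[C@]1(C)O[C@H]1CC/C(C)=C/CC/C(C)=C/CC[C@@H](C)CC(=O)OC(C)(C)C | intermediate
7 | (13R)-3β,18-dihydroxy-15-tert-butoxy-15-oxolabdan-8-yl cation (5α-H, 9α-H, 10β-Me, 4α-CH2OH) | OC[C@]1(C)[C@@H](O)CC[C@@]2(C)[C@H]1CC[C+](C)[C@@H]2CC[C@@H](C)CC(=O)OC(C)(C)C | intermediate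
8 | (13R)-3β,18-dihydroxy-15-tert-butoxy-15-oxohaliman-5-yl cation (8β-Me, 9β-Me, 10α-H) | OC[C@]1(C)[C@@H](O)CC[C@@H]2[C+]1CC[C@H](C)[C@@]2(C)CC[C@@H](C)CC(=O)OC(C)(C)C | intermediate
9 | tert-butyl (13R)-3β,18-dihydroxyhalim-5-en-15-oate (4β-Me, 8β-Me, 9β-Me, 10α-H) | OC[C@]1(C)[C@@H](O)CC[C@@H]2C1=CC[C@H](C)[C@@]2(C)CC[C@@H](C)CC(=O)OC(C)(C)C | intermediate
10 | tert-butyl (13R)-18-acetoxy-3β-hydroxyhalim-5-en-15-oate | CC(=O)OC[C@]1(C)[C@@H](O)CC[C@@H]2C1=CC[C@H](C)[C@@]2(C)CC[C@@H](C)CC(=O)OC(C)(C)C | intermediate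
11 | tert-butyl (13R)-18-acetoxy-3β-(imidazol-1-ylthiocarbonyloxy)halim-5-en-15-oate | CC(=O)OC[C@]1(C)[C@@H](OC(=S)n3ccnc3)CC[C@@H]2C1=CC[C@H](C)[C@@]2(C)CC[C@@H](C)CC(=O)OC(C)(C)C | intermediate
12 | tert-butyl (13R)-18-acetoxyhalim-5-en-15-oate | CC(=O)OC[C@]1(C)CCC[C@@H]2C1=CC[C@H](C)[C@@]2(C)CC[C@@H](C)CC(=O)OC(C)(C)C | intermediate
13 | trimethylsilyl (13R)-18-acetoxyhalim-5-en-15-oate | CC(=O)OC[C@]1(C)CCC[C@@H]2C1=CC[C@H](C)[C@@]2(C)CC[C@@H](C)CC(=O)O[Si](C)(C)C | intermediate
14 | (13R)-18-acetoxyhalim-5-en-15-oic acid, (3R)-5-[(1R,2S,5R,8aS)-5-(acetoxymethyl)-1,2,5-trimethyl-1,2,3,5,6,7,8,8a-octahydronaphthalen-1-yl]-3-methylpentanoic acid | CC(=O)OC[C@]1(C)CCC[C@@H]2C1=CC[C@H](C)[C@@]2(C)CC[C@@H](C)CC(=O)O | target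

**Total step count:** 8. **Longest linear sequence:** 8.

**The three steps most likely to fail**

**Step 5.**
- Risks: the hydroxymethyl group slows C4–O ionisation, so hydride shift of the epoxide to a carbonyl compound may compete. The cation may also be quenched early to labdenes, or lose H5 or H10 to give the more stable tetrasubstituted alkene instead of the 5-ene.
- Fallback: it sets out from 6 and comes back at 9, and gives up kinetic termination.
  - Compound 6 is cyclised and equilibrated with BF3·OEt2 (CH2Cl2, −78 to −10 °C). Under these conditions C8 cations of this type run to the tetrasubstituted alkene, giving tert-butyl (13R)-3β,18-dihydroxyhalim-5(10)-en-15-oate F1.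
  - F1 is then moved uphill by a contra-thermodynamic positional isomerisation ([Ir(dF(CF3)ppy)2(5,5'-d(CF3)bpy)]PF6, CrCl2, 2,4,6-collidine, MeOH, blue light).
  - The excited photocatalyst oxidises only the electron-rich tetrasubstituted alkene. The radical cation is deprotonated at C6, and divalent chromium captures the allyl radical at the less hindered C6.
  - Methanol protonates the trivalent allylchromium in SE2' fashion at C10 from the α-face, because the β-face carries the 4β- and 9β-methyls. This gives 9, which is too hard to oxidise to react again.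

**Step 3.**
- Risk: three similar trisubstituted alkenes compete, so the yield of the terminal alcohol may be poor.
- Fallback: it sets out from 4 and comes back at 5, replacing C–H oxidation by degradation and rebuilding of the chain end.
  - Terminal-selective bromohydrin formation (NBS, THF–H2O, 0 °C) gives tert-butyl (3R,6E,10E)-14-bromo-15-hydroxy-3,7,11,15-tetramethylhexadeca-6,10-dienoate F2.
  - K2CO3 in MeOH closes F2 to tert-butyl (3R,6E,10E)-13-(3,3-dimethyloxiran-2-yl)-3,7,11-trimethyltrideca-6,10-dienoate F3.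
  - H5IO6 in THF–Et2O cleaves F3 to tert-butyl (3R,6E,10E)-3,7,11-trimethyl-14-oxotetradeca-6,10-dienoate F4.
  - The stabilised ylide 2-(triphenylphosphoranylidene)propanal (toluene, 90 °C) converts F4 E-selectively into tert-butyl (3R,6E,10E,14E)-3,7,11,15-tetramethyl-16-oxohexadeca-6,10,14-trienoate F5.
  - NaBH4 with CeCl3·7H2O (MeOH, 0 °C) reduces F5 to 5.

**Step 7.**
- Risks: the C3 radical is homoallylic to the 5-ene and sits next to quaternary C4, so 3-exo closure and reopening to a ring-contracted tertiary radical is possible. The hindered axial thiocarbamate may also form slowly in step 6.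
- Fallback: it sets out from 10 (step 6 stopped after the acetylation) and comes back at 12, removing the oxygen by an ionic route.
  - Dess–Martin periodinane (CH2Cl2, rt) gives tert-butyl (13R)-18-acetoxy-3-oxohalim-5-en-15-oate F6, which cannot conjugate because C4 is quaternary.
  - TsNHNH2 (EtOH, 70 °C) gives its 4-toluenesulfonylhydrazone F7.
  - Catecholborane (CHCl3, −10 °C) followed by NaOAc·3H2O at reflux reduces F7 to the methylene compound 12. Both esters and the alkene are left in place.

**Further compounds**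
F1 | step 5 | tert-butyl (13R)-3β,18-dihydroxyhalim-5(10)-en-15-oate | OC[C@]1(C)[C@@H](O)CCC2=C1CC[C@H](C)[C@@]2(C)CC[C@@H](C)CC(=O)OC(C)(C)C
F2 | step 3 | tert-butyl (3R,6E,10E)-14-bromo-15-hydroxy-3,7,11,15-tetramethylhexadeca-6,10-dienoate (C14 epimers) | CC(C)(O)C(Br)CC/C(C)=C/CC/C(C)=C/CC[C@@H](C)CC(=O)OC(C)(C)C
F3 | step 3 | tert-butyl (3R,6E,10E)-13-(3,3-dimethyloxiran-2-yl)-3,7,11-trimethyltrideca-6,10-dienoate (epoxide epimers) | CC1(C)OC1CC/C(C)=C/CC/C(C)=C/CC[C@@H](C)CC(=O)OC(C)(C)C
F4 | step 3 | tert-butyl (3R,6E,10E)-3,7,11-trimethyl-14-oxotetradeca-6,10-dienoate | O=CCC/C(C)=C/CC/C(C)=C/CC[C@@H](C)CC(=O)OC(C)(C)C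
F5 | step 3 | tert-butyl (3R,6E,10E,14E)-3,7,11,15-tetramethyl-16-oxohexadeca-6,10,14-trienoate | O=C/C(C)=C/CC/C(C)=C/CC/C(C)=C/CC[C@@H](C)CC(=O)OC(C)(C)C
F6 | step 7 | tert-butyl (13R)-18-acetoxy-3-oxohalim-5-en-15-oate | CC(=O)OC[C@]1(C)C(=O)CC[C@@H]2C1=CC[C@H](C)[C@@]2(C)CC[C@@H](C)CC(=O)OC(C)(C)C
F7 | step 7 | tert-butyl (13R)-18-acetoxy-3-(4-toluenesulfonylhydrazono)halim-5-en-15-oate | CC(=O)OC[C@]1(C)C(=NNS(=O)(=O)c3ccc(C)cc3)CC[C@@H]2C1=CC[C@H](C)[C@@]2(C)CC[C@@H](C)CC(=O)OC(C)(C)C
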